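**Retrosynthetic overview**
1. Last C–C bond (C8–C7): trans-selective alkylation of the lithium enolate of (R)-lactone 22 (closed dihydrobenzofuran arm) with benzylic bromide 15 (open diol arm); one global desilylation finishes the synthesis.
2. Lactone 22: Negishi coupling of a benzylzinc with 4-bromofuran-2(5H)-one, then Ru–BINAP hydrogenation sets C8'.
3. Key C–O bond: both arms come from one racemic anti-1,2-diaryl-1,3-diol (10). A chiral phosphoric acid closes the dihydrobenzofuran C7–O bond of the 1R,2R enantiomer only (→ 11) and leaves the 1S,2S enantiomer (12) as the open arm.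
4. Racemic 10: anti-selective aldol of arylacetate 5 with O-benzylvanillin, ester reduction, hydrogenolysis; 5 comes from methyl 5-bromovanillate by Pd-catalysed Reformatsky arylation.
5. Ring order: dihydrobenzofuran (step 6), then the butenolide/lactone ring is attached (steps 13–14); all benzene rings are bought.

The catalyst enantiomers in steps 6 and 14 are chosen from the sense of induction observed on the first run; C7 is the benzylic O-bearing carbon of a C3 side chain, C8 its neighbour, TBS = tert-butyldimethylsilyl.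

**Route**

Step 1
Reactants: 1 methyl 3-bromo-4-hydroxy-5-methoxybenzoate
Product: 2 methyl 4-(benzyloxy)-3-bromo-5-methoxybenzoate
Conditions: BnBr, K2CO3, DMF, 60 °C
Reagents that add atoms: benzyl bromide BrCc1ccccc1
Why: Williamson ether synthesis on the phenoxide masks the phenol for the organometallic steps; no stereocentre is involved.

Step 2
Reactants: 2 methyl 4-(benzyloxy)-3-bromo-5-methoxybenzoate; 3 ethyl bromoacetate
Product: 5 methyl 4-(benzyloxy)-3-(2-ethoxy-2-oxoethyl)-5-methoxybenzoate, via Reformatsky reagent 4 (not isolated)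
Conditions: Zn dust (TMSCl-activated), 3, THF, 40 °C; then 2, Pd2(dba)3 (2.5 mol %), XPhos (10 mol %), THF, 65 °C
Reagents that add atoms: none
Why: Palladium-catalysed Negishi-type coupling of a zinc ester enolate (Reformatsky reagent) with an electron-poor aryl bromide gives the arylacetate and tolerates both esters; no stereocentre is formed.

Step 3
Reactants: 5 methyl 4-(benzyloxy)-3-(2-ethoxy-2-oxoethyl)-5-methoxybenzoate; 6 4-(benzyloxy)-3-methoxybenzaldehyde
Product: 8 racemic ethyl (2R*,3S*)-2-[2-(benzyloxy)-3-methoxy-5-(methoxycarbonyl)phenyl]-3-[4-(benzyloxy)-3-methoxyphenyl]-3-hydroxypropanoate (anti aldol), via lithium enolate 7 (not isolated)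
Conditions: LiN(SiMe3)2 (1.05 equiv), THF, −78 °C; then 6, −78 → 0 °C; AcOH quench; minor syn isomer removed by chromatography
Reagents that add atoms: none
Why: Reversible ester aldol addition under thermodynamic control, where the lithium aldolate settles in the Zimmerman–Traxler chelate with both aryl groups equatorial (the sense of the Ivanov reaction), sets the anti relation of C7 and C8 as a racemate.

Step 4
Reactants: 8 racemic anti aldol ester
Product: 9 racemic methyl 4-(benzyloxy)-3-{(1S*,2S*)-1-[4-(benzyloxy)-3-methoxyphenyl]-1,3-dihydroxypropan-2-yl}-5-methoxybenzoate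
Conditions: LiBH4 (2 equiv), THF, 0 °C → rt
Reagents that add atoms: none
Why: Hydroxyl-assisted borohydride reduction takes the aliphatic β-hydroxy ester much faster than the electron-rich methyl benzoate; both stereocentres are carried over (the C8 descriptor changes only because the CIP priorities change).

Step 5
Reactants: 9 racemic dibenzyl diol
Product: 10 racemic methyl 3-[(1S*,2S*)-1,3-dihydroxy-1-(4-hydroxy-3-methoxyphenyl)propan-2-yl]-4-hydroxy-5-methoxybenzoate
Conditions: H2 (1 atm), palladium on carbon (Pd/C, 10 %), EtOAc–MeOH, rt, stopped at full debenzylation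
Reagents that add atoms: none
Why: Hydrogenolysis of the two aryl benzyl ethers is far faster in neutral medium than cleavage of the benzylic alcohol; stereocentres are untouched.

Step 6
Reactants: 10 racemic tetraol
Product: 11 methyl (2S,3R)-2-(4-hydroxy-3-methoxyphenyl)-3-(hydroxymethyl)-7-methoxy-2,3-dihydro-1-benzofuran-5-carboxylate and 12 methyl 3-[(1S,2S)-1,3-dihydroxy-1-(4-hydroxy-3-methoxyphenyl)propan-2-yl]-4-hydroxy-5-methoxybenzoate (unreacted enantiomer of 10, recovered)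
Conditions: TRIP [3,3'-bis(2,4,6-triisopropylphenyl)-1,1'-binaphthyl-2,2'-diyl hydrogen phosphate] (5 mol %, enantiomer chosen for the configuration of 11), 4 Å molecular sieves, CH2Cl2–MeCN (5:1), −20 °C, run to about 52–55 % conversion; chromatographic separation
Reagents that add atoms: none
Why: Proposed new method: kinetic resolution by enantiomer-selective dehydrative cycloetherification under a chiral phosphoric acid. The catalyst bridges the acidic ring B phenol (to P=O) and the benzylic C7 hydroxyl (to P–OH), so water leaves with quinone-methide-like help from the para-hydroxyl of ring A while the phenol oxygen closes the five-membered ring from the opposite face (inversion at C7, C8 untouched). Only the 1R,2R enantiomer is expected to fit this arrangement in the chiral pocket, giving trans-(2S,3R)-11; (1S,2S)-12 keeps its configuration because ionisation is followed at once by ring closure and does not return to the diol. The closest known reaction types are phosphoric-acid-catalysed 1,6-additions to para-quinone methides made from para-hydroxybenzyl alcohols, Brønsted-acid-catalysed stereospecific intramolecular substitution of benzylic alcohols, and the achiral acid closure of such diols to trans-phenylcoumarans.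

Step 7
Reactants: 12 (1S,2S)-tetraol
Product: 13 methyl 4-(TBS-oxy)-3-{(1S,2S)-1,3-bis(TBS-oxy)-1-[4-(TBS-oxy)-3-methoxyphenyl]propan-2-yl}-5-methoxybenzoate
Conditions: TBSCl (6 equiv), imidazole, DMAP (cat.), DMF, 40 °C
Reagents that add atoms: tert-butyldimethylsilyl chloride CC(C)(C)[Si](C)(C)Cl
Why: Silyl ether formation without a strong Lewis acid caps both phenols first, so the benzylic alcohol cannot cyclise; configuration is retained.

Step 8
Reactants: 13 tetra-TBS ester
Product: 14 {4-(TBS-oxy)-3-[(1S,2S)-1,3-bis(TBS-oxy)-1-(4-(TBS-oxy)-3-methoxyphenyl)propan-2-yl]-5-methoxyphenyl}methanol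
Conditions: iBu2AlH (3 equiv), CH2Cl2, −78 → 0 °C; Rochelle salt work-up
Reagents that add atoms: none
Why: Hydride reduction of the methyl benzoate to the benzylic alcohol; silyl ethers and stereocentres are inert.

Step 9
Reactants: 14 benzylic alcohol
Product: 15 benzylic bromide, tert-butyl{4-(bromomethyl)-2-[(1S,2S)-1,3-bis(TBS-oxy)-1-(4-(TBS-oxy)-3-methoxyphenyl)propan-2-yl]-6-methoxyphenoxy}dimethylsilane
Conditions: CBr4, PPh3, CH2Cl2, 0 °C; used at once
Reagents that add atoms: carbon tetrabromide BrC(Br)(Br)Br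
Why: Appel bromination of a primary benzylic alcohol under neutral conditions; no stereocentre is touched.

Step 10
Reactants: 11 dihydrobenzofuran diol ester
Product: 16 methyl (2S,3R)-3-[(TBS-oxy)methyl]-2-[4-(TBS-oxy)-3-methoxyphenyl]-7-methoxy-2,3-dihydro-1-benzofuran-5-carboxylate
Conditions: TBSCl (3 equiv), imidazole, DMF, rt
Reagents that add atoms: tert-butyldimethylsilyl chloride CC(C)(C)[Si](C)(C)Cl
Why: Silyl ether formation on the phenol and the primary alcohol; configuration is retained.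

Step 11
Reactants: 16 bis-TBS ester
Product: 17 {(2S,3R)-3-[(TBS-oxy)methyl]-2-[4-(TBS-oxy)-3-methoxyphenyl]-7-methoxy-2,3-dihydro-1-benzofuran-5-yl}methanol
Conditions: iBu2AlH (3 equiv), CH2Cl2, −78 → 0 °C; Rochelle salt work-up
Reagents that add atoms: none
Why: Hydride reduction of the aryl ester to the benzylic alcohol; the cyclic benzylic ether and the stereocentres are inert.

Step 12
Reactants: 17 benzylic alcohol
Product: 18 (2S,3R)-5-(chloromethyl)-3-[(TBS-oxy)methyl]-2-[4-(TBS-oxy)-3-methoxyphenyl]-7-methoxy-2,3-dihydro-1-benzofuran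
Conditions: N-chlorosuccinimide, PPh3, CH2Cl2, 0 °C
Reagents that add atoms: N-chlorosuccinimide O=C1CCC(=O)N1Cl
Why: Appel-type chlorination gives the benzylic chloride, the preferred precursor for zinc insertion with little Wurtz coupling.

Step 13
Reactants: 18 benzylic chloride; 19 4-bromofuran-2(5H)-one
Product: 21 4-({(2S,3R)-3-[(TBS-oxy)methyl]-2-[4-(TBS-oxy)-3-methoxyphenyl]-7-methoxy-2,3-dihydro-1-benzofuran-5-yl}methyl)furan-2(5H)-one, via benzylzinc chloride 20 (not isolated)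
Conditions: Zn dust, LiCl, THF, rt; then 19, Pd(OAc)2 (2 mol %), SPhos (4 mol %), THF, rt
Reagents that add atoms: none
Why: Zinc insertion into the benzylic chloride followed by Negishi sp3–sp2 coupling with the vinylogous acyl bromide gives the β-benzyl butenolide; existing stereocentres are remote and untouched.

Step 14
Reactants: 21 butenolide
Product: 22 (4R)-4-({(2S,3R)-3-[(TBS-oxy)methyl]-2-[4-(TBS-oxy)-3-methoxyphenyl]-7-methoxy-2,3-dihydro-1-benzofuran-5-yl}methyl)oxolan-2-one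
Conditions: Ru(OAc)2(BINAP) (1 mol %) of the handedness required for 22, H2 (80 atm), MeOH–CH2Cl2, 50 °C
Reagents that add atoms: none
Why: Ruthenium–BINAP asymmetric hydrogenation of a β-substituted butenolide, a known reaction class, delivers hydrogen to one face of the trisubstituted alkene and sets C8' as R under catalyst control.

Step 15
Reactants: 22 (R)-lactone; 15 benzylic bromide
Product: 24 hexa-TBS ether of the target, (3R,4R)-3,4-dibenzyl lactone, via lactone lithium enolate 23 (not isolated)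
Conditions: LiN(SiMe3)2 (1.1 equiv), THF, −78 °C; then 15, DMPU, −78 → −40 °C
Reagents that add atoms: none
Why: Alkylation of the β-substituted butyrolactone enolate takes place anti to the C4 substituent (the standard dibenzylbutyrolactone lignan alkylation), which sets C8 as R, trans to C8'.

Step 16
Reactants: 24 hexa-TBS ether
Product: 25 CNP0186558.2 (target)
Conditions: Bu4NF/AcOH (1:1, 10 equiv), THF, 0 °C → rt
Reagents that add atoms: none
Why: Acetic-acid-buffered fluoride desilylation removes all six silyl groups near neutrality, so the lactone stays closed and the open benzylic diol arm neither cyclises nor epimerises.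

**Compound list**

1 | methyl 3-bromo-4-hydroxy-5-methoxybenzoate (methyl 5-bromovanillate) | COC(=O)c1cc(Br)c(O)c(OC)c1 | starting material
2 | methyl 4-(benzyloxy)-3-bromo-5-methoxybenzoate | COC(=O)c1cc(Br)c(OCc2ccccc2)c(OC)c1 | intermediate
3 | ethyl bromoacetate | CCOC(=O)CBr | starting material
4 | ethyl (bromozincio)acetate, Reformatsky reagent | CCOC(=O)C[Zn]Br | intermediate
5 | methyl 4-(benzyloxy)-3-(2-ethoxy-2-oxoethyl)-5-methoxybenzoate | CCOC(=O)Cc1cc(C(=O)OC)cc(OC)c1OCc1ccccc1 | intermediate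
6 | 4-(benzyloxy)-3-methoxybenzaldehyde (O-benzylvanillin) | COc1cc(C=O)ccc1OCc1ccccc1 | starting material
7 | lithium enolate of 5 (enolate geometry not defined) | [Li]OC(OCC)=Cc1cc(C(=O)OC)cc(OC)c1OCc1ccccc1 | intermediate
8 | racemic ethyl (2R*,3S*)-2-[2-(benzyloxy)-3-methoxy-5-(methoxycarbonyl)phenyl]-3-[4-(benzyloxy)-3-methoxyphenyl]-3-hydroxypropanoate (both enantiomers shown) | COc1cc([C@@H](O)[C@H](C(=O)OCC)c2cc(C(=O)OC)cc(OC)c2OCc2ccccc2)ccc1OCc1ccccc1.COc1cc([C@H](O)[C@@H](C(=O)OCC)c2cc(C(=O)OC)cc(OC)c2OCc2ccccc2)ccc1OCc1ccccc1 | intermediate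
9 | racemic methyl 4-(benzyloxy)-3-{(1S*,2S*)-1-[4-(benzyloxy)-3-methoxyphenyl]-1,3-dihydroxypropan-2-yl}-5-methoxybenzoate (both enantiomers shown) | COc1cc([C@@H](O)[C@H](CO)c2cc(C(=O)OC)cc(OC)c2OCc2ccccc2)ccc1OCc1ccccc1.COc1cc([C@H](O)[C@@H](CO)c2cc(C(=O)OC)cc(OC)c2OCc2ccccc2)ccc1OCc1ccccc1 | intermediate
10 | racemic methyl 3-[(1S*,2S*)-1,3-dihydroxy-1-(4-hydroxy-3-methoxyphenyl)propan-2-yl]-4-hydroxy-5-methoxybenzoate (both enantiomers shown) | COc1cc([C@@H](O)[C@H](CO)c2cc(C(=O)OC)cc(OC)c2O)ccc1O.COc1cc([C@H](O)[C@@H](CO)c2cc(C(=O)OC)cc(OC)c2O)ccc1O | intermediate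
11 | methyl (2S,3R)-2-(4-hydroxy-3-methoxyphenyl)-3-(hydroxymethyl)-7-methoxy-2,3-dihydro-1-benzofuran-5-carboxylate | COC(=O)c1cc(OC)c2c(c1)[C@H](CO)[C@@H](c1ccc(O)c(OC)c1)O2 | intermediate
12 | methyl 3-[(1S,2S)-1,3-dihydroxy-1-(4-hydroxy-3-methoxyphenyl)propan-2-yl]-4-hydroxy-5-methoxybenzoate | COc1cc([C@@H](O)[C@H](CO)c2cc(C(=O)OC)cc(OC)c2O)ccc1O | intermediate
13 | methyl 4-(TBS-oxy)-3-{(1S,2S)-1,3-bis(TBS-oxy)-1-[4-(TBS-oxy)-3-methoxyphenyl]propan-2-yl}-5-methoxybenzoate | COc1cc([C@@H](O[Si](C)(C)C(C)(C)C)[C@H](CO[Si](C)(C)C(C)(C)C)c2cc(C(=O)OC)cc(OC)c2O[Si](C)(C)C(C)(C)C)ccc1O[Si](C)(C)C(C)(C)C | intermediate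
14 | {4-(TBS-oxy)-3-[(1S,2S)-1,3-bis(TBS-oxy)-1-(4-(TBS-oxy)-3-methoxyphenyl)propan-2-yl]-5-methoxyphenyl}methanol | COc1cc([C@@H](O[Si](C)(C)C(C)(C)C)[C@H](CO[Si](C)(C)C(C)(C)C)c2cc(CO)cc(OC)c2O[Si](C)(C)C(C)(C)C)ccc1O[Si](C)(C)C(C)(C)C | intermediate
15 | benzylic bromide of 14 (CH2OH replaced by CH2Br; 1S,2S side chain, four TBS ethers) | COc1cc([C@@H](O[Si](C)(C)C(C)(C)C)[C@H](CO[Si](C)(C)C(C)(C)C)c2cc(CBr)cc(OC)c2O[Si](C)(C)C(C)(C)C)ccc1O[Si](C)(C)C(C)(C)C | intermediate
16 | methyl (2S,3R)-3-[(TBS-oxy)methyl]-2-[4-(TBS-oxy)-3-methoxyphenyl]-7-methoxy-2,3-dihydro-1-benzofuran-5-carboxylate | COC(=O)c1cc(OC)c2c(c1)[C@H](CO[Si](C)(C)C(C)(C)C)[C@@H](c1ccc(O[Si](C)(C)C(C)(C)C)c(OC)c1)O2 | intermediate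
17 | {(2S,3R)-3-[(TBS-oxy)methyl]-2-[4-(TBS-oxy)-3-methoxyphenyl]-7-methoxy-2,3-dihydro-1-benzofuran-5-yl}methanol | OCc1cc(OC)c2c(c1)[C@H](CO[Si](C)(C)C(C)(C)C)[C@@H](c1ccc(O[Si](C)(C)C(C)(C)C)c(OC)c1)O2 | intermediate
18 | (2S,3R)-5-(chloromethyl)-3-[(TBS-oxy)methyl]-2-[4-(TBS-oxy)-3-methoxyphenyl]-7-methoxy-2,3-dihydro-1-benzofuran | ClCc1cc(OC)c2c(c1)[C@H](CO[Si](C)(C)C(C)(C)C)[C@@H](c1ccc(O[Si](C)(C)C(C)(C)C)c(OC)c1)O2 | intermediate
19 | 4-bromofuran-2(5H)-one | O=C1OCC(Br)=C1 | starting material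
20 | benzylzinc chloride from 18 | Cl[Zn]Cc1cc(OC)c2c(c1)[C@H](CO[Si](C)(C)C(C)(C)C)[C@@H](c1ccc(O[Si](C)(C)C(C)(C)C)c(OC)c1)O2 | intermediate
21 | 4-({(2S,3R)-3-[(TBS-oxy)methyl]-2-[4-(TBS-oxy)-3-methoxyphenyl]-7-methoxy-2,3-dihydro-1-benzofuran-5-yl}methyl)furan-2(5H)-one | O=C1OCC(Cc2cc(OC)c3c(c2)[C@H](CO[Si](C)(C)C(C)(C)C)[C@@H](c2ccc(O[Si](C)(C)C(C)(C)C)c(OC)c2)O3)=C1 | intermediate
22 | (4R)-4-({(2S,3R)-3-[(TBS-oxy)methyl]-2-[4-(TBS-oxy)-3-methoxyphenyl]-7-methoxy-2,3-dihydro-1-benzofuran-5-yl}methyl)oxolan-2-one | O=C1OC[C@H](Cc2cc(OC)c3c(c2)[C@H](CO[Si](C)(C)C(C)(C)C)[C@@H](c2ccc(O[Si](C)(C)C(C)(C)C)c(OC)c2)O3)C1 | intermediate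
23 | lithium enolate of 22 | [Li]OC1=C[C@@H](Cc2cc(OC)c3c(c2)[C@H](CO[Si](C)(C)C(C)(C)C)[C@@H](c2ccc(O[Si](C)(C)C(C)(C)C)c(OC)c2)O3)CO1 | intermediate
24 | hexa-TBS ether of the target: (3R,4R)-oxolan-2-one with the 1S,2S open-arm benzyl group at C3 and the (2S,3R)-dihydrobenzofuranylmethyl group at C4 | COc1cc([C@@H](O[Si](C)(C)C(C)(C)C)[C@H](CO[Si](C)(C)C(C)(C)C)c2cc(C[C@H]3C(=O)OC[C@@H]3Cc3cc(OC)c4c(c3)[C@H](CO[Si](C)(C)C(C)(C)C)[C@@H](c3ccc(O[Si](C)(C)C(C)(C)C)c(OC)c3)O4)cc(OC)c2O[Si](C)(C)C(C)(C)C)ccc1O[Si](C)(C)C(C)(C)C | intermediate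
25 | CNP0186558.2 | COc1cc([C@@H](O)[C@H](CO)c2cc(C[C@H]3C(=O)OC[C@@H]3Cc3cc(OC)c4c(c3)[C@H](CO)[C@@H](c3ccc(O)c(OC)c3)O4)cc(OC)c2O)ccc1O | target

**Totals**
Total step count: 16. Longest linear sequence: 13 steps (1–6, then 10–16).

**Three steps most likely to fail, with fallbacks**

Step 6 (the new resolution by ring closure; risk: low selectivity factor, giving 11 and 12 of insufficient enantiopurity). The fallback sets out from 10 and comes back at 11 and 12. Racemic 10 is separated by preparative supercritical-fluid chromatography on an amylose tris(3,5-dimethylphenylcarbamate) phase into 12 and its mirror image, methyl 3-[(1R,2R)-1,3-dihydroxy-1-(4-hydroxy-3-methoxyphenyl)propan-2-yl]-4-hydroxy-5-methoxybenzoate F1. F1 is then closed with an achiral acid (pyridinium p-toluenesulfonate, CH2Cl2, rt), the known acid-catalysed phenylcoumaran closure through the quinone methide, which gives the trans product 11 under control of C8.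

Step 3 (risk: modest anti/syn ratio in the ester aldol). The fallback sets out from 5 and comes back at 9. The ethyl ester of 5 is saponified selectively (LiOH, 1.05 equiv, THF–H2O, 0 °C) to [2-(benzyloxy)-3-methoxy-5-(methoxycarbonyl)phenyl]acetic acid F2. The dilithium enediolate of F2 (LiN(iPr)2, 2.1 equiv, THF, −78 °C) is added to 6 and the aldolate is left to equilibrate at 0 °C to rt, the carboxylic-acid-dianion aldol known to favour the anti acid, which gives racemic (2R*,3S*)-2-[2-(benzyloxy)-3-methoxy-5-(methoxycarbonyl)phenyl]-3-[4-(benzyloxy)-3-methoxyphenyl]-3-hydroxypropanoic acid F3. BH3·SMe2 (THF, 0 °C) then reduces the carboxylic acid of F3 in the presence of the aryl ester, and this gives 9.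

Step 14 (risk: level of induction of the hydrogenation on this substrate). The fallback sets out from 18 and comes back at 22, replacing steps 13 and 14 by auxiliary control. The sodium enolate of the known imide reagent (4R)-4-benzyl-3-(4-tert-butoxy-4-oxobutanoyl)-1,3-oxazolidin-2-one (NaN(SiMe3)2, THF, −78 °C) is alkylated with 18 (NaI, 10 mol %), anti to the auxiliary benzyl group, to give (4R)-4-benzyl-3-[(2R)-4-tert-butoxy-2-({(2S,3R)-3-[(TBS-oxy)methyl]-2-[4-(TBS-oxy)-3-methoxyphenyl]-7-methoxy-2,3-dihydro-1-benzofuran-5-yl}methyl)-4-oxobutanoyl]-1,3-oxazolidin-2-one F4. LiBH4 (THF–H2O, 0 °C) removes the auxiliary from F4 and gives tert-butyl (3R)-4-hydroxy-3-({(2S,3R)-3-[(TBS-oxy)methyl]-2-[4-(TBS-oxy)-3-methoxyphenyl]-7-methoxy-2,3-dihydro-1-benzofuran-5-yl}methyl)butanoate F5. Catalytic camphorsulfonic acid in toluene at 60 °C then lactonises F5 to 22.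

**Further compounds**

F1 | step 6 | methyl 3-[(1R,2R)-1,3-dihydroxy-1-(4-hydroxy-3-methoxyphenyl)propan-2-yl]-4-hydroxy-5-methoxybenzoate | COc1cc([C@H](O)[C@@H](CO)c2cc(C(=O)OC)cc(OC)c2O)ccc1O
F2 | step 3 | [2-(benzyloxy)-3-methoxy-5-(methoxycarbonyl)phenyl]acetic acid | OC(=O)Cc1cc(C(=O)OC)cc(OC)c1OCc1ccccc1
F3 | step 3 | racemic (2R*,3S*)-2-[2-(benzyloxy)-3-methoxy-5-(methoxycarbonyl)phenyl]-3-[4-(benzyloxy)-3-methoxyphenyl]-3-hydroxypropanoic acid (both enantiomers shown) | COc1cc([C@@H](O)[C@H](C(=O)O)c2cc(C(=O)OC)cc(OC)c2OCc2ccccc2)ccc1OCc1ccccc1.COc1cc([C@H](O)[C@@H](C(=O)O)c2cc(C(=O)OC)cc(OC)c2OCc2ccccc2)ccc1OCc1ccccc1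
F4 | step 14 | (4R)-4-benzyl-3-[(2R)-4-tert-butoxy-2-({(2S,3R)-3-[(TBS-oxy)methyl]-2-[4-(TBS-oxy)-3-methoxyphenyl]-7-methoxy-2,3-dihydro-1-benzofuran-5-yl}methyl)-4-oxobutanoyl]-1,3-oxazolidin-2-one | O=C1OC[C@@H](Cc2ccccc2)N1C(=O)[C@@H](CC(=O)OC(C)(C)C)Cc1cc(OC)c2c(c1)[C@H](CO[Si](C)(C)C(C)(C)C)[C@@H](c1ccc(O[Si](C)(C)C(C)(C)C)c(OC)c1)O2
F5 | step 14 | tert-butyl (3R)-4-hydroxy-3-({(2S,3R)-3-[(TBS-oxy)methyl]-2-[4-(TBS-oxy)-3-methoxyphenyl]-7-methoxy-2,3-dihydro-1-benzofuran-5-yl}methyl)butanoate | OC[C@@H](CC(=O)OC(C)(C)C)Cc1cc(OC)c2c(c1)[C@H](CO[Si](C)(C)C(C)(C)C)[C@@H](c1ccc(O[Si](C)(C)C(C)(C)C)c(OC)c1)O2
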